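The cyclohexane ring is opened at C1–C2 and C3–C4. This releases the C2–C3 ethano unit that lies between the quaternary carbinol C1 and the cis-3,4-diol, which is read as a masked cis-alkene. Vinyltriphenylphosphonium bromide delivers this unit. The malonate carbanion at C1 of an acyclic (R)-α-silyloxy aldehyde (C1–C6–C5–C4) adds to its CH2 end, and the ylide so formed olefinates the C4 aldehyde, closing the cyclohexene in one operation. The purchased C5 stereocentre then directs hydroxylation at C1 and, through the bridged 1,5-lactone, dihydroxylation at C3/C4. Selective 1,3-diacylation of quinide and acid hydrolysis complete the synthesis.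

Key step: step 4

Remark: quinic acid numbering is used throughout, also for acyclic precursors. C1 is quaternary, C2 and C6 are methylene, C3 is the acylated carbinol, C4 and C5 are carbinols, and C7 is the carboxyl carbon. The β face is the face of C7 and 5-O; the α face is the face of 1-O, 3-O and 4-O.

Step 1
Reactants: 1 (S)-2-hydroxybut-3-en-1-yl 4-methylbenzenesulfonate
Product: 2 (S)-2-[(tert-butyldimethylsilyl)oxy]but-3-en-1-yl 4-methylbenzenesulfonate
Conditions: TBSCl, imidazole, DMF, 0 °C → rt
Reagents that add atoms: tert-butyldimethylsilyl chloride, CC(C)(C)[Si](C)(C)Cl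
Why: Imidazole-promoted silylation of the secondary allylic alcohol leaves the C–O bond at the stereocentre (future C5) untouched, so its configuration is retained.

Step 2
Reactants: 2 (S)-2-[(tert-butyldimethylsilyl)oxy]but-3-en-1-yl 4-methylbenzenesulfonate, 3 dimethyl malonate
Product: 4 dimethyl 2-{(2R)-2-[(tert-butyldimethylsilyl)oxy]but-3-en-1-yl}malonate
Conditions: NaH, NaI (10 mol %), DMF, 0 → 70 °C
Reagents that add atoms: none
Why: Malonic ester alkylation (SN2 at the primary tosylate) forms C1–C6, and the soft, weakly basic nucleophile spares the silyl ether, the alkene and the stereocentre (the descriptor changes only through CIP priorities).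

Step 3
Reactants: 4 dimethyl 2-{(2R)-2-[(tert-butyldimethylsilyl)oxy]but-3-en-1-yl}malonate
Product: 5 dimethyl 2-{(2R)-2-[(tert-butyldimethylsilyl)oxy]-3-oxopropyl}malonate
Conditions: O3, CH2Cl2, −78 °C; then PPh3, −78 °C → rt
Reagents that add atoms: ozone, [O-][O+]=O
Why: Ozonolysis with reductive work-up cleaves the only alkene to the C4 aldehyde under neutral conditions, so the α-silyloxy stereocentre should not epimerise.

Step 4
Reactants: 5 dimethyl 2-{(2R)-2-[(tert-butyldimethylsilyl)oxy]-3-oxopropyl}malonate, 6 vinyltriphenylphosphonium bromide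
Product: 9 dimethyl (5R)-5-[(tert-butyldimethylsilyl)oxy]cyclohex-3-ene-1,1-dicarboxylate, via sodium malonate enolate 7 (not isolated), via phosphonium ylide 8 (not isolated)
Conditions: NaH (1.0 equiv), THF, 0 °C; then CH2=CHPPh3Br, THF–DMF, rt → 50 °C
Reagents that add atoms: none
Why: NaH removes only the malonate C–H of 5, by far the most acidic proton, and the soft carbanion 7 adds to the CH2 terminus of the vinylphosphonium salt (Michael addition, forms C1–C2) to give the non-stabilised ylide 8. Intramolecular Wittig olefination (6-exo-trig attack of the ylide carbon on C4=O, oxaphosphetane, loss of Ph3P=O) then forms C3=C4 and closes the carbocycle; the sequence is the classical vinylphosphonium cycloalkene annulation of ω-oxoalkyl malonates. The six-membered ring enforces the cis alkene, no new stereocentre arises because C1 carries two identical esters, and C5 is carried through unchanged. After the Michael step C1 is quaternary, so no acidic proton is left to quench the ylide, and while C1 is deprotonated a retro-Michael loss of malonate is blocked. The step needs C-alkylation and ring closure to outrun enolisation of the α-silyloxy aldehyde, which is secured by exactly one equivalent of base, a carbanion too weak to deprotonate C5–H, and the fast intramolecular carbonyl attack.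

Step 5
Reactants: 9 dimethyl (5R)-5-[(tert-butyldimethylsilyl)oxy]cyclohex-3-ene-1,1-dicarboxylate
Product: 10 methyl (5R)-5-[(tert-butyldimethylsilyl)oxy]cyclohex-3-ene-1-carboxylate (mixture of C1 epimers)
Conditions: LiCl, H2O (2 equiv), DMSO, 150 °C
Reagents that add atoms: none
Why: Krapcho dealkoxycarbonylation (chloride attack on a methyl group, loss of CO2, protonation) removes the activating ester, and the C1 epimer mixture is inconsequential because C1 is planarised in the next step.

Step 6
Reactants: 10 methyl (5R)-5-[(tert-butyldimethylsilyl)oxy]cyclohex-3-ene-1-carboxylate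
Product: 12 methyl (1S,5R)-1-hydroxy-5-[(tert-butyldimethylsilyl)oxy]cyclohex-3-ene-1-carboxylate, via potassium ester enolate 11 (not isolated)
Conditions: KN(SiMe3)2, THF, −78 °C; then 3-phenyl-2-(phenylsulfonyl)oxaziridine, −78 °C; sat. aq. NH4Cl
Reagents that add atoms: 3-phenyl-2-(phenylsulfonyl)oxaziridine, O=S(=O)(c1ccccc1)N1OC1c1ccccc1
Why: In this enolate hydroxylation with a Davis oxaziridine the pseudoaxial β-silyloxy group at C5 blocks the 1,3-related β trajectory at the exocyclic enolate, so oxygen should enter from the α face and leave the ester cis to 5-O.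

Step 7
Reactants: 12 methyl (1S,5R)-1-hydroxy-5-[(tert-butyldimethylsilyl)oxy]cyclohex-3-ene-1-carboxylate
Product: 14 (1S,5R)-1-hydroxy-6-oxabicyclo[3.2.1]oct-3-en-7-one, via dihydroxy ester 13 (not isolated)
Conditions: Bu4NF, THF, 0 °C → rt; then DBU (cat.), toluene, 90 °C (removal of MeOH)
Reagents that add atoms: none
Why: Fluoride desilylation followed by lactonisation (intramolecular transesterification) closes the bridged γ-lactone only from the epimer with the ester cis to 5-OH, so the step also removes any C1 epimer from step 6.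

Step 8
Reactants: 14 (1S,5R)-1-hydroxy-6-oxabicyclo[3.2.1]oct-3-en-7-one
Product: 15 (−)-quinide, (1S,3R,4R,5R)-1,3,4-trihydroxy-6-oxabicyclo[3.2.1]octan-7-one
Conditions: OsO4 (2 mol %), NMO, acetone–H2O, 0 °C → rt
Reagents that add atoms: N-methylmorpholine N-oxide, C[N+]1([O-])CCOCC1; water, O
Why: In this Upjohn syn-dihydroxylation OsO4 should attack the exo (α) face of the C3=C4 alkene, anti to the two-atom lactone bridge, which sets C3 and C4 cis to each other and trans to 5-O.

Step 9
Reactants: 16 caffeic acid
Product: 17 (E)-3,4-diacetoxycinnamic acid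
Conditions: Ac2O, pyridine, rt; aqueous work-up
Reagents that add atoms: acetic anhydride, CC(=O)OC(C)=O
Why: Acetylation masks the catechol against acylation and oxidation, any mixed anhydride at the acid is hydrolysed on work-up, and the E alkene is untouched.

Step 10
Reactants: 17 (E)-3,4-diacetoxycinnamic acid
Product: 18 (E)-3,4-diacetoxycinnamoyl chloride
Conditions: (COCl)2, DMF (cat.), CH2Cl2, 0 °C → rt
Reagents that add atoms: oxalyl chloride, O=C(Cl)C(=O)Cl
Why: Acid chloride formation through the Vilsmeier-type chloroiminium species is mild enough for the aryl acetates and the cinnamoyl alkene.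

Step 11
Reactants: 15 (−)-quinide, 18 (E)-3,4-diacetoxycinnamoyl chloride (2.2 equiv)
Product: 19 1,3-di-O-[(E)-3,4-diacetoxycinnamoyl]quinide
Conditions: pyridine, DMAP (cat.), CH2Cl2, −10 °C → rt
Reagents that add atoms: none
Why: In this DMAP-catalysed esterification the equatorial 3-OH and the exposed bridgehead 1-OH should acylate faster than the axial 4-OH, which is flanked by 3-O and 5-O in the rigid lactone.

Step 12
Reactants: 19 1,3-di-O-[(E)-3,4-diacetoxycinnamoyl]quinide
Product: 20 1,3-dicaffeoylquinic acid
Conditions: 1 M aq. HCl–THF, rt, several days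
Reagents that add atoms: water, O
Why: Acid-catalysed hydrolysis cleaves the four aryl acetates and opens the strained 1,5-lactone, while the conjugated, hindered caffeoyl esters at O1 and O3 persist and acyl migration, which is base-promoted, is avoided.

Compound list
1 | (S)-2-hydroxybut-3-en-1-yl 4-methylbenzenesulfonate | Cc1ccc(cc1)S(=O)(=O)OC[C@@H](O)C=C | starting material
2 | (S)-2-[(tert-butyldimethylsilyl)oxy]but-3-en-1-yl 4-methylbenzenesulfonate | Cc1ccc(cc1)S(=O)(=O)OC[C@@H](O[Si](C)(C)C(C)(C)C)C=C | intermediate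
3 | dimethyl malonate | COC(=O)CC(=O)OC | starting material
4 | dimethyl 2-{(2R)-2-[(tert-butyldimethylsilyl)oxy]but-3-en-1-yl}malonate | COC(=O)C(C[C@@H](O[Si](C)(C)C(C)(C)C)C=C)C(=O)OC | intermediate
5 | dimethyl 2-{(2R)-2-[(tert-butyldimethylsilyl)oxy]-3-oxopropyl}malonate | COC(=O)C(C[C@@H](O[Si](C)(C)C(C)(C)C)C=O)C(=O)OC | intermediate
6 | vinyltriphenylphosphonium bromide | C=C[P+](c1ccccc1)(c1ccccc1)c1ccccc1.[Br-] | starting material
7 | sodium enolate of 5 (malonate carbanion at C1) | [Na+].COC(=O)[C-](C[C@@H](O[Si](C)(C)C(C)(C)C)C=O)C(=O)OC | intermediate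
8 | phosphonium ylide from addition of 7 to 6 | COC(=O)C(CC=P(c1ccccc1)(c1ccccc1)c1ccccc1)(C[C@@H](O[Si](C)(C)C(C)(C)C)C=O)C(=O)OC | intermediate
9 | dimethyl (5R)-5-[(tert-butyldimethylsilyl)oxy]cyclohex-3-ene-1,1-dicarboxylate | COC(=O)C1(C(=O)OC)CC=C[C@H](O[Si](C)(C)C(C)(C)C)C1 | intermediate
10 | methyl (5R)-5-[(tert-butyldimethylsilyl)oxy]cyclohex-3-ene-1-carboxylate (C1 epimers) | COC(=O)C1CC=C[C@H](O[Si](C)(C)C(C)(C)C)C1 | intermediate
11 | potassium enolate of 10 | [K+].COC([O-])=C1CC=C[C@H](O[Si](C)(C)C(C)(C)C)C1 | intermediate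
12 | methyl (1S,5R)-1-hydroxy-5-[(tert-butyldimethylsilyl)oxy]cyclohex-3-ene-1-carboxylate | COC(=O)[C@]1(O)CC=C[C@H](O[Si](C)(C)C(C)(C)C)C1 | intermediate
13 | methyl (1S,5R)-1,5-dihydroxycyclohex-3-ene-1-carboxylate | COC(=O)[C@]1(O)CC=C[C@H](O)C1 | intermediate
14 | (1S,5R)-1-hydroxy-6-oxabicyclo[3.2.1]oct-3-en-7-one | O=C1O[C@H]2C=CC[C@]1(O)C2 | intermediate
15 | (−)-quinide, (1S,3R,4R,5R)-1,3,4-trihydroxy-6-oxabicyclo[3.2.1]octan-7-one | O=C1O[C@H]2[C@H](O)[C@H](O)C[C@]1(O)C2 | intermediate
16 | caffeic acid | O=C(O)/C=C/c1ccc(O)c(O)c1 | starting material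
17 | (E)-3,4-diacetoxycinnamic acid | CC(=O)Oc1ccc(/C=C/C(=O)O)cc1OC(C)=O | intermediate
18 | (E)-3,4-diacetoxycinnamoyl chloride | CC(=O)Oc1ccc(/C=C/C(=O)Cl)cc1OC(C)=O | intermediate
19 | 1,3-di-O-[(E)-3,4-diacetoxycinnamoyl]quinide | O=C1O[C@H]2[C@H](O)[C@H](OC(=O)/C=C/c3ccc(OC(C)=O)c(OC(C)=O)c3)C[C@]1(OC(=O)/C=C/c4ccc(OC(C)=O)c(OC(C)=O)c4)C2 | intermediate
20 | 1,3-dicaffeoylquinic acid | O=C(/C=C/c1ccc(O)c(O)c1)O[C@@H]1C[C@@](OC(=O)/C=C/c2ccc(O)c(O)c2)(C(=O)O)C[C@@H](O)[C@@H]1O | target

Total step count: 12. Longest linear sequence: 10 (steps 1–8, 11, 12).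

Steps most likely to fail

**Step 4.** Proton transfer from C5–H to the ylide, followed by epimerisation or retro-Michael cleavage of the β-malonyl aldehyde, may outrun ring closure. The fallback builds the same ring by two separate bond formations. It sets out from 4. C-allylation of the malonate carbon (NaH, allyl bromide, THF) should give dimethyl 2-allyl-2-{(2R)-2-[(tert-butyldimethylsilyl)oxy]but-3-en-1-yl}malonate F1. Ring-closing metathesis of its two terminal alkenes (second-generation Grubbs catalyst, CH2Cl2, 40 °C) expels ethene and comes back to the route at 9.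

**Step 6.** Facial selectivity at the flexible exocyclic enolate may be poor, which would waste material as the C1 epimer. The fallback fixes C1 by a cage instead of by induction and sets out from 9.
- Bu4NF, then heating with catalytic DBU, should close the lactone with the ester that lies cis to 5-OH. This gives methyl (1R,5R)-7-oxo-6-oxabicyclo[3.2.1]oct-3-ene-1-carboxylate F2.
- Me3SnOH in 1,2-dichloroethane should hydrolyse the remaining methyl ester to (1R,5R)-7-oxo-6-oxabicyclo[3.2.1]oct-3-ene-1-carboxylic acid F3.
- Barton decarboxylative hydroxylation (N-hydroxypyridine-2-thione ester, O2, t-BuSH, hν, then P(OMe)3) replaces the bridgehead carboxyl by OH. Retention is enforced by the bicycle, and the sequence comes back at 14.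

**Step 11.** Over-acylation at 4-OH or incomplete acylation of the tertiary 1-OH may erode the regioselectivity. The fallback acylates the two positions one after the other and sets out from 15.
- 2,2-Dimethoxypropane with catalytic TsOH in acetone should give 3,4-O-isopropylidenequinide F4.
- Acylation of its only free hydroxyl with 18 (pyridine, DMAP) gives 1-O-[(E)-3,4-diacetoxycinnamoyl]-3,4-O-isopropylidenequinide F5.
- Aqueous trifluoroacetic acid in CH2Cl2 removes the acetonide to give 1-O-[(E)-3,4-diacetoxycinnamoyl]quinide F6.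
- One equivalent of 18 at low temperature then acylates the equatorial 3-OH in preference to the axial 4-OH and comes back at 19.

Further compounds
F1 | step 4 | dimethyl 2-allyl-2-{(2R)-2-[(tert-butyldimethylsilyl)oxy]but-3-en-1-yl}malonate | COC(=O)C(CC=C)(C[C@@H](O[Si](C)(C)C(C)(C)C)C=C)C(=O)OC
F2 | step 6 | methyl (1R,5R)-7-oxo-6-oxabicyclo[3.2.1]oct-3-ene-1-carboxylate | O=C1O[C@H]2C=CC[C@]1(C(=O)OC)C2
F3 | step 6 | (1R,5R)-7-oxo-6-oxabicyclo[3.2.1]oct-3-ene-1-carboxylic acid | O=C1O[C@H]2C=CC[C@]1(C(=O)O)C2
F4 | step 11 | 3,4-O-isopropylidenequinide | O=C1O[C@H]2[C@@H]3OC(C)(C)O[C@@H]3C[C@]1(O)C2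
F5 | step 11 | 1-O-[(E)-3,4-diacetoxycinnamoyl]-3,4-O-isopropylidenequinide | O=C1O[C@H]2[C@@H]3OC(C)(C)O[C@@H]3C[C@]1(OC(=O)/C=C/c4ccc(OC(C)=O)c(OC(C)=O)c4)C2
F6 | step 11 | 1-O-[(E)-3,4-diacetoxycinnamoyl]quinide | O=C1O[C@H]2[C@H](O)[C@H](O)C[C@]1(OC(=O)/C=C/c3ccc(OC(C)=O)c(OC(C)=O)c3)C2
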